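**Retrosynthetic overview**
- The C2' ketone comes from oxidation of a C2' carbinol. That carbinol is the bought stereocentre (L-valine series); it is erased only after it has set C1'.
- The C1' senecioate comes from acylation of the benzylic alcohol of a 1,2-anti diol that is mono-silylated at O2'.
- Key disconnection C8–C1': electroreductive Cr/Ni-catalysed arylation of (S)-2-silyloxy-3-methylbutanal with 8-iodo-7-methoxycoumarin under Felkin–Anh 1,2-induction.
- Fragments: the aryl iodide from umbelliferone (iodination, O-methylation); the aldehyde from methyl (S)-2-hydroxy-3-methylbutanoate (silylation, DIBAL).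
- No ring is formed; the coumarin bicycle is bought intact.

Assumption: umbelliferone, methyl (S)-2-hydroxy-3-methylbutanoate and 3-methylbut-2-enoyl chloride are taken as commercial; the single stereocentre of the target is (R).

**Route**

Step 1
Reactants: 1 umbelliferone (7-hydroxy-2H-chromen-2-one)
Product: 2 7-hydroxy-8-iodo-2H-chromen-2-one
Conditions: I2 (1.0 equiv), KI, 20% aq. NH3, rt; then dil. H2SO4
Reagents that add atoms: iodine, II
Why: Electrophilic aromatic iodination of the phenolate goes to C8, the position ortho to O7 that 7-hydroxycoumarins normally substitute; no stereocentre is involved.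

Step 2
Reactants: 2 7-hydroxy-8-iodo-2H-chromen-2-one
Product: 3 8-iodo-7-methoxy-2H-chromen-2-one
Conditions: MeI, K2CO3, acetone, reflux
Reagents that add atoms: iodomethane, CI
Why: Williamson ether synthesis on the acidic coumarin phenol; the lactone and the aryl iodide are inert to K2CO3/MeI.

Step 3
Reactants: 4 methyl (S)-2-hydroxy-3-methylbutanoate
Product: 5 methyl (S)-2-(tert-butyldimethylsilyloxy)-3-methylbutanoate
Conditions: TBSCl, imidazole, DMF, rt
Reagents that add atoms: tert-butyldimethylsilyl chloride, CC(C)(C)[Si](C)(C)Cl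
Why: Imidazole-promoted O-silylation (Corey conditions) touches no bond at the stereocentre, so the bought (S) centre is retained; the bulky non-chelating silyl group is what later enforces Felkin–Anh addition.

Step 4
Reactants: 5 methyl (S)-2-(tert-butyldimethylsilyloxy)-3-methylbutanoate
Product: 6 (S)-2-(tert-butyldimethylsilyloxy)-3-methylbutanal
Conditions: DIBAL-H (1.1 equiv), CH2Cl2, −78 °C; MeOH, then aq. Rochelle salt
Reagents that add atoms: none
Why: Partial DIBAL reduction of an α-silyloxy ester stops at the tetrahedral aluminium hemiacetal at −78 °C and releases the aldehyde only on work-up, under non-basic conditions that do not epimerise C2 (use 6 fresh).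

Step 5
Reactants: 3 8-iodo-7-methoxy-2H-chromen-2-one; 6 (S)-2-(tert-butyldimethylsilyloxy)-3-methylbutanal (1.3 equiv)
Product: 8 8-[(1R,2S)-2-(tert-butyldimethylsilyloxy)-1-hydroxy-3-methylbutyl]-7-methoxy-2H-chromen-2-one, via TMS ether 7 (not isolated)
Conditions: CrCl2 (15 mol %), NiCl2·neocuproine (3 mol %), TMSCl (2 equiv), LiCl, nBu4NPF6, DMF, undivided cell, Al(+)|Ni foam(−), 3 mA, ca. 2.2 F/mol, rt; then 1 M HCl/THF, 0 °C, 15 min
Reagents that add atoms: none
Why: Proposed new method: the cathode keeps a catalytic Cr(III)/Cr(II) couple turning over with the Al anode as terminal reductant, at a potential positive of coumarin and aldehyde reduction; Ni(0) inserts into the C8–I bond of 3 and transfers the aryl group to chromium, and the resulting σ-aryl-Cr(III) species is inert to the lactone/enoate but adds to 6 through the polar Felkin–Anh transition state (C–OTBS anti to the incoming aryl, approach past H rather than i-Pr), so the valine-derived C2' centre sets C1' as the 1,2-anti (1'R,2'S) adduct; TMSCl strips the Cr(III) alkoxide as TMS ether 7 to close the cycle. The closest known reaction type is the Nozaki–Hiyama–Kishi reaction in its electrochemical chromium-catalytic form (alkenyl and simple aryl halides with unhindered aldehydes), which has not been shown for a di-ortho-substituted coumarinyl iodide or for substrate-controlled addition to an α-silyloxy aldehyde.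

Step 6
Reactants: 8 8-[(1R,2S)-2-(tert-butyldimethylsilyloxy)-1-hydroxy-3-methylbutyl]-7-methoxy-2H-chromen-2-one; 9 3-methylbut-2-enoyl chloride
Product: 10 (1R,2S)-2-(tert-butyldimethylsilyloxy)-1-(7-methoxy-2-oxo-2H-chromen-8-yl)-3-methylbutyl 3-methylbut-2-enoate
Conditions: pyridine (3 equiv), DMAP (0.2 equiv), CH2Cl2, 0 °C → rt
Reagents that add atoms: none
Why: DMAP-catalysed acylation (nucleophilic catalysis) with the weak base pyridine instead of Et3N avoids the vinylketene pathway to the deconjugated ester, and since only the O–H bond reacts, C1' keeps its (R) configuration.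

Step 7
Reactants: 10 (1R,2S)-2-(tert-butyldimethylsilyloxy)-1-(7-methoxy-2-oxo-2H-chromen-8-yl)-3-methylbutyl 3-methylbut-2-enoate
Product: 11 (1R,2S)-2-hydroxy-1-(7-methoxy-2-oxo-2H-chromen-8-yl)-3-methylbutyl 3-methylbut-2-enoate
Conditions: HF·pyridine, pyridine/THF, 0 °C → rt
Reagents that add atoms: none
Why: Fluoride-mediated desilylation in a buffered, mildly acidic medium removes the secondary TBS group without the base catalysis that would cause 1,2-acyl migration, lactone opening or ester cleavage.

Step 8
Reactants: 11 (1R,2S)-2-hydroxy-1-(7-methoxy-2-oxo-2H-chromen-8-yl)-3-methylbutyl 3-methylbut-2-enoate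
Product: 12 (1R)-1-(7-methoxy-2-oxo-2H-chromen-8-yl)-3-methyl-2-oxobutyl 3-methylbut-2-enoate (CNP0130048.1)
Conditions: Dess–Martin periodinane (1.5 equiv), CH2Cl2, 0 °C → rt
Reagents that add atoms: none
Why: Dess–Martin oxidation under neutral, non-enolising conditions turns the relay carbinol C2' into the isopropyl ketone without epimerising the now acidic benzylic C1'–H, leaving the (R) centre set in step 5.

**Compound list**
1 | umbelliferone (7-hydroxy-2H-chromen-2-one) | Oc1ccc2ccc(=O)oc2c1 | starting material
2 | 7-hydroxy-8-iodo-2H-chromen-2-one | Oc1ccc2ccc(=O)oc2c1I | intermediate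
3 | 8-iodo-7-methoxy-2H-chromen-2-one | COc1ccc2ccc(=O)oc2c1I | intermediate
4 | methyl (S)-2-hydroxy-3-methylbutanoate | COC(=O)[C@@H](O)C(C)C | starting material
5 | methyl (S)-2-(tert-butyldimethylsilyloxy)-3-methylbutanoate | COC(=O)[C@@H](O[Si](C)(C)C(C)(C)C)C(C)C | intermediate
6 | (S)-2-(tert-butyldimethylsilyloxy)-3-methylbutanal | O=C[C@@H](O[Si](C)(C)C(C)(C)C)C(C)C | intermediate
7 | 8-[(1R,2S)-2-(tert-butyldimethylsilyloxy)-3-methyl-1-(trimethylsilyloxy)butyl]-7-methoxy-2H-chromen-2-one | COc1ccc2ccc(=O)oc2c1[C@@H](O[Si](C)(C)C)[C@@H](O[Si](C)(C)C(C)(C)C)C(C)C | intermediate (not isolated)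
8 | 8-[(1R,2S)-2-(tert-butyldimethylsilyloxy)-1-hydroxy-3-methylbutyl]-7-methoxy-2H-chromen-2-one | COc1ccc2ccc(=O)oc2c1[C@@H](O)[C@@H](O[Si](C)(C)C(C)(C)C)C(C)C | intermediate
9 | 3-methylbut-2-enoyl chloride (senecioyl chloride) | CC(C)=CC(=O)Cl | starting material
10 | (1R,2S)-2-(tert-butyldimethylsilyloxy)-1-(7-methoxy-2-oxo-2H-chromen-8-yl)-3-methylbutyl 3-methylbut-2-enoate | COc1ccc2ccc(=O)oc2c1[C@@H](OC(=O)C=C(C)C)[C@@H](O[Si](C)(C)C(C)(C)C)C(C)C | intermediate
11 | (1R,2S)-2-hydroxy-1-(7-methoxy-2-oxo-2H-chromen-8-yl)-3-methylbutyl 3-methylbut-2-enoate | COc1ccc2ccc(=O)oc2c1[C@@H](OC(=O)C=C(C)C)[C@@H](O)C(C)C | intermediate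
12 | (1R)-1-(7-methoxy-2-oxo-2H-chromen-8-yl)-3-methyl-2-oxobutyl 3-methylbut-2-enoate | COc1ccc2ccc(=O)oc2c1[C@@H](OC(=O)C=C(C)C)C(=O)C(C)C | target

**Step count and risks**
Total steps: 8. Longest linear sequence: 6 (steps 1, 2, 5, 6, 7, 8; the aldehyde branch 3, 4, 5, 6, 7, 8 is equally long).

Steps most likely to fail:

1. Step 5 (proposed new electro-NHK arylation). Risks are sluggish aryl transfer from the di-ortho-substituted iodide, cathodic side reactions, and only moderate Felkin selectivity (expected anti:syn of about 5:1). The minor syn (1'S,2'S) isomer must be removed by chromatography at 8, because after step 8 it would become the enantiomer of the target. Fallback with known chemistry, setting out from 3 and 6 and returning at 8: iodine–magnesium exchange on 3 with iPrMgCl·LiCl in THF at −40 °C gives (7-methoxy-2-oxo-2H-chromen-8-yl)magnesium chloride F1; this is added to 6 at −78 °C and quenched with aq. NH4Cl, giving 8 directly by a Felkin–Anh-controlled Grignard addition.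

2. Step 6 (acylation of the hindered benzylic alcohol). Risks are low conversion or the β,γ-unsaturated (3-methylbut-3-enoate) isomer. Fallback setting out from 8 and returning at 10: Steglich coupling of 8 with (diethoxyphosphoryl)acetic acid (DIC, DMAP, CH2Cl2) gives (1R,2S)-2-(tert-butyldimethylsilyloxy)-1-(7-methoxy-2-oxo-2H-chromen-8-yl)-3-methylbutyl 2-(diethoxyphosphoryl)acetate F2; Horner–Wadsworth–Emmons olefination of F2 with acetone (NaH, THF, 0 °C → rt) then builds the conjugated C=C after the ester bond is in place and gives 10.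

3. Step 7 (desilylation next to an ester). Risks are slow cleavage of the hindered TBS ether or O1'→O2' acyl migration in 11. Fallback setting out from 10 and returning at 12, bypassing 11 and step 8: direct oxidative desilylation of 10 with Jones reagent (CrO3/H2SO4, acetone, 0 °C), so the carbinol is oxidised as soon as it is unmasked; this makes no new compound (F0).

**Further compounds**
F1 | step 5 | (7-methoxy-2-oxo-2H-chromen-8-yl)magnesium chloride | COc1ccc2ccc(=O)oc2c1[Mg]Cl
F2 | step 6 | (1R,2S)-2-(tert-butyldimethylsilyloxy)-1-(7-methoxy-2-oxo-2H-chromen-8-yl)-3-methylbutyl 2-(diethoxyphosphoryl)acetate | COc1ccc2ccc(=O)oc2c1[C@@H](OC(=O)CP(=O)(OCC)OCC)[C@@H](O[Si](C)(C)C(C)(C)C)C(C)C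
F0 | step 7 | none | none
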